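**Retrosynthetic overview**
- Last, the 5,6-diol is unmasked from a p-methoxybenzylidene acetal; the aryl–O–C1 bond comes from a Mitsunobu coupling of 7-hydroxy-8-methoxycoumarin with the C1–C8 (E)-allylic alcohol.
- The allylic alcohol comes from an (E)-enoate, whose C4–C5 bond is the key bond: a chelation-controlled vinylogous Mukaiyama aldol between the silyl dienolate of methyl 3-methylbut-2-enoate and (S)-2-(PMB-oxy)-3-methylbut-3-enal. This sets C5 and the E-alkene.
- The aldehyde comes from methyl (R)-glycerate acetonide: C6 is taken from the chiral pool, the ester becomes methyl ketone then isopropenyl, and PMP-acetal opening with DIBAL-H places PMB on the secondary oxygen.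
- Rings: the benzene ring is bought; the only ring built for the target is the coumarin pyranone (Pechmann, first step). The dioxolanes are protecting groups only.

Assumption: the target is read as 7-{[(2E,5S,6S)-5,6-dihydroxy-3,7-dimethylocta-2,7-dien-1-yl]oxy}-8-methoxy-2H-chromen-2-one (syn-diol), and compounds 1, 3 and 6 and all named reagents are catalogue chemicals.

**Route**

Step 1
Reactants: 1 2-methoxyresorcinol
Product: 2 7-hydroxy-8-methoxycoumarin
Conditions: DL-malic acid, conc. H2SO4, 105 °C; pour onto ice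
Reagents that add atoms: DL-malic acid, OC(CC(=O)O)C(=O)O
Why: Von Pechmann condensation, in which malic acid is decarbonylated to formylacetic acid that attacks the position ortho to one OH and para to the other and then lactonises; because 1 is C2-symmetric only the 7-hydroxy-8-methoxy isomer can form.

Step 2
Reactants: 3 methyl 3-methylbut-2-enoate
Product: 5 1-methoxy-3-methyl-1-(trimethylsilyloxy)buta-1,3-diene, via lithium dienolate 4 (not isolated)
Conditions: LDA (commercial solution), THF, −78 °C; then TMSCl, −78 °C → rt; distil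
Reagents that add atoms: chlorotrimethylsilane, C[Si](C)(C)Cl
Why: Kinetic γ-deprotonation by LDA gives the extended ester dienolate, which TMSCl traps on oxygen (O-silylation) to give the silyl dienol ether used as the vinylogous aldol donor.

Step 3
Reactants: 6 methyl (R)-2,2-dimethyl-1,3-dioxolane-4-carboxylate
Product: 7 (R)-N-methoxy-N,2,2-trimethyl-1,3-dioxolane-4-carboxamide
Conditions: MeNH(OMe)·HCl, iPrMgCl, THF, −20 °C
Reagents that add atoms: N,O-dimethylhydroxylamine hydrochloride, CNOC.Cl
Why: Weinreb amide formation by aminolysis of the ester with the magnesium amide is fast at −20 °C and leaves the α-alkoxy stereocentre untouched.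

Step 4
Reactants: 7 (R)-N-methoxy-N,2,2-trimethyl-1,3-dioxolane-4-carboxamide
Product: 8 (R)-1-(2,2-dimethyl-1,3-dioxolan-4-yl)ethan-1-one
Conditions: MeMgBr, THF, 0 °C; aq. NH4Cl
Reagents that add atoms: methylmagnesium bromide, C[Mg]Br
Why: Weinreb ketone synthesis, in which the magnesium chelate stops after one methyl addition and releases the ketone only on quench, so no tertiary alcohol forms and the α-centre is not epimerised.

Step 5
Reactants: 8 (R)-1-(2,2-dimethyl-1,3-dioxolan-4-yl)ethan-1-one
Product: 9 (S)-2,2-dimethyl-4-(prop-1-en-2-yl)-1,3-dioxolane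
Conditions: Ph3PCH3Br, KHMDS (commercial solution), THF, −78 °C → rt; distil (volatile)
Reagents that add atoms: methyltriphenylphosphonium bromide, C[P+](c1ccccc1)(c1ccccc1)c1ccccc1.[Br-]
Why: Wittig methylenation with the unstabilised ylide at low temperature outruns enolisation of the α-alkoxy ketone, so the isopropenyl group is installed with the stereocentre intact (R becomes S only through the change in CIP priorities).

Step 6
Reactants: 9 (S)-2,2-dimethyl-4-(prop-1-en-2-yl)-1,3-dioxolane
Product: 10 (S)-3-methylbut-3-ene-1,2-diol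
Conditions: Dowex 50W-X8 (H+), MeOH/H2O 9:1, rt; filter, concentrate
Reagents that add atoms: none
Why: Acid-catalysed acetonide hydrolysis on a sulfonic acid resin is too mild to ionise the allylic alcohol and lets the water-soluble diol be isolated by filtration and evaporation.

Step 7
Reactants: 10 (S)-3-methylbut-3-ene-1,2-diol
Product: 11 (4S)-2-(4-methoxyphenyl)-4-(prop-1-en-2-yl)-1,3-dioxolane (mixture of epimers at the acetal carbon)
Conditions: 4-MeOC6H4CH(OMe)2, PPTS (cat.), CH2Cl2, rt
Reagents that add atoms: 4-methoxybenzaldehyde dimethyl acetal, COc1ccc(C(OC)OC)cc1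
Why: Acid-catalysed transacetalisation gives the five-membered p-methoxybenzylidene acetal, which sets up delivery of a PMB group to the secondary oxygen; the acetal stereocentre is uncontrolled and is destroyed in the next step.

Step 8
Reactants: 11 (4S)-2-(4-methoxyphenyl)-4-(prop-1-en-2-yl)-1,3-dioxolane
Product: 12 (S)-2-[(4-methoxybenzyl)oxy]-3-methylbut-3-en-1-ol
Conditions: DIBAL-H, CH2Cl2, −78 → 0 °C; Rochelle salt
Reagents that add atoms: none
Why: Regioselective reductive acetal opening, in which DIBAL-H coordinates the less hindered primary oxygen, cleaves that C–O bond and delivers hydride to the oxocarbenium ion, leaving PMB on the secondary oxygen and the primary alcohol free.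

Step 9
Reactants: 12 (S)-2-[(4-methoxybenzyl)oxy]-3-methylbut-3-en-1-ol
Product: 13 (S)-2-[(4-methoxybenzyl)oxy]-3-methylbut-3-enal
Conditions: Dess–Martin periodinane, CH2Cl2, 0 °C → rt; use crude at once
Reagents that add atoms: none
Why: Dess–Martin oxidation is neutral and fast, so the α-alkoxy-β,γ-unsaturated aldehyde forms without epimerisation or migration of the double bond.

Step 10
Reactants: 13 (S)-2-[(4-methoxybenzyl)oxy]-3-methylbut-3-enal; 5 1-methoxy-3-methyl-1-(trimethylsilyloxy)buta-1,3-diene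
Product: 14 methyl (2E,5S,6S)-5-hydroxy-6-[(4-methoxybenzyl)oxy]-3,7-dimethylocta-2,7-dienoate
Conditions: MgBr2·OEt2 (3 equiv), CH2Cl2, −78 → −20 °C; 1 M HCl work-up
Reagents that add atoms: none
Why: Chelation-controlled vinylogous Mukaiyama aldol reaction, in which Mg(II) ties the aldehyde oxygen and the α-OPMB oxygen into a five-membered chelate and the dienolate attacks through its γ-carbon from the face opposite the isopropenyl group (Cram-chelate model), setting C5 as S (syn to C6) and giving the (E)-enoate.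

Step 11
Reactants: 14 methyl (2E,5S,6S)-5-hydroxy-6-[(4-methoxybenzyl)oxy]-3,7-dimethylocta-2,7-dienoate
Product: 15 methyl (E)-4-[(4S,5S)-2-(4-methoxyphenyl)-5-(prop-1-en-2-yl)-1,3-dioxolan-4-yl]-3-methylbut-2-enoate (mixture of epimers at the acetal carbon)
Conditions: DDQ, 4 Å MS, CH2Cl2, 0 °C
Reagents that add atoms: none
Why: Oikawa–Yonemitsu oxidative acetalisation, in which DDQ oxidises the PMB ether to an oxocarbenium ion that the neighbouring C5 hydroxyl traps under anhydrous conditions, protecting both oxygens at once without touching C5 or C6 (the new acetal centre is uncontrolled and is removed in step 14).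

Step 12
Reactants: 15 methyl (E)-4-[(4S,5S)-2-(4-methoxyphenyl)-5-(prop-1-en-2-yl)-1,3-dioxolan-4-yl]-3-methylbut-2-enoate
Product: 16 (E)-4-[(4S,5S)-2-(4-methoxyphenyl)-5-(prop-1-en-2-yl)-1,3-dioxolan-4-yl]-3-methylbut-2-en-1-ol
Conditions: DIBAL-H (2.5 equiv), CH2Cl2, −78 °C; Rochelle salt
Reagents that add atoms: none
Why: DIBAL-H 1,2-reduction of the α,β-unsaturated ester at −78 °C gives the (E)-allylic alcohol, and at that temperature the p-methoxybenzylidene acetal is not opened.

Step 13
Reactants: 16 (E)-4-[(4S,5S)-2-(4-methoxyphenyl)-5-(prop-1-en-2-yl)-1,3-dioxolan-4-yl]-3-methylbut-2-en-1-ol; 2 7-hydroxy-8-methoxycoumarin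
Product: 17 8-methoxy-7-{[(E)-4-[(4S,5S)-2-(4-methoxyphenyl)-5-(prop-1-en-2-yl)-1,3-dioxolan-4-yl]-3-methylbut-2-en-1-yl]oxy}-2H-chromen-2-one
Conditions: PPh3, DIAD, THF, 0 °C → rt
Reagents that add atoms: none
Why: Mitsunobu etherification, in which the acidic coumarin 7-OH (pKa about 8) displaces the activated primary allylic alcohol by SN2 without allylic transposition and without opening the lactone.

Step 14
Reactants: 17 8-methoxy-7-{[(E)-4-[(4S,5S)-2-(4-methoxyphenyl)-5-(prop-1-en-2-yl)-1,3-dioxolan-4-yl]-3-methylbut-2-en-1-yl]oxy}-2H-chromen-2-one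
Product: 18 7-{[(2E,5S,6S)-5,6-dihydroxy-3,7-dimethylocta-2,7-dien-1-yl]oxy}-8-methoxy-2H-chromen-2-one (CNP0214345.1)
Conditions: AcOH/THF/H2O 3:1:1, rt
Reagents that add atoms: none
Why: Mild acid hydrolysis of the p-methoxybenzylidene acetal releases the syn-diol; the allylic aryl ether, the allylic alcohol and the lactone survive these conditions, and no stereocentre is involved.

**Compound list**

1 | 2-methoxyresorcinol (2-methoxybenzene-1,3-diol) | COc1c(O)cccc1O | starting material
2 | 7-hydroxy-8-methoxycoumarin (7-hydroxy-8-methoxy-2H-chromen-2-one) | COc1c(O)ccc2ccc(=O)oc12 | intermediate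
3 | methyl 3-methylbut-2-enoate | COC(=O)C=C(C)C | starting material
4 | lithium 1-methoxy-3-methylbuta-1,3-dien-1-olate (lithium dienolate) | [Li+].[O-]C(OC)=CC(C)=C | intermediate
5 | 1-methoxy-3-methyl-1-(trimethylsilyloxy)buta-1,3-diene (ketene acetal geometry immaterial) | COC(=CC(C)=C)O[Si](C)(C)C | intermediate
6 | methyl (R)-2,2-dimethyl-1,3-dioxolane-4-carboxylate | COC(=O)[C@H]1COC(C)(C)O1 | starting material
7 | (R)-N-methoxy-N,2,2-trimethyl-1,3-dioxolane-4-carboxamide | CON(C)C(=O)[C@H]1COC(C)(C)O1 | intermediate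
8 | (R)-1-(2,2-dimethyl-1,3-dioxolan-4-yl)ethan-1-one | CC(=O)[C@H]1COC(C)(C)O1 | intermediate
9 | (S)-2,2-dimethyl-4-(prop-1-en-2-yl)-1,3-dioxolane | C=C(C)[C@H]1COC(C)(C)O1 | intermediate
10 | (S)-3-methylbut-3-ene-1,2-diol | C=C(C)[C@H](O)CO | intermediate
11 | (4S)-2-(4-methoxyphenyl)-4-(prop-1-en-2-yl)-1,3-dioxolane (both acetal epimers) | C=C(C)[C@H]1COC(c2ccc(OC)cc2)O1 | intermediate
12 | (S)-2-[(4-methoxybenzyl)oxy]-3-methylbut-3-en-1-ol | C=C(C)[C@H](OCc1ccc(OC)cc1)CO | intermediate
13 | (S)-2-[(4-methoxybenzyl)oxy]-3-methylbut-3-enal | C=C(C)[C@H](OCc1ccc(OC)cc1)C=O | intermediate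
14 | methyl (2E,5S,6S)-5-hydroxy-6-[(4-methoxybenzyl)oxy]-3,7-dimethylocta-2,7-dienoate | C=C(C)[C@H](OCc1ccc(OC)cc1)[C@@H](O)C/C(C)=C/C(=O)OC | intermediate
15 | methyl (E)-4-[(4S,5S)-2-(4-methoxyphenyl)-5-(prop-1-en-2-yl)-1,3-dioxolan-4-yl]-3-methylbut-2-enoate (both acetal epimers) | C=C(C)[C@@H]1OC(c2ccc(OC)cc2)O[C@H]1C/C(C)=C/C(=O)OC | intermediate
16 | (E)-4-[(4S,5S)-2-(4-methoxyphenyl)-5-(prop-1-en-2-yl)-1,3-dioxolan-4-yl]-3-methylbut-2-en-1-ol (both acetal epimers) | C=C(C)[C@@H]1OC(c2ccc(OC)cc2)O[C@H]1C/C(C)=C/CO | intermediate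
17 | 8-methoxy-7-{[(E)-4-[(4S,5S)-2-(4-methoxyphenyl)-5-(prop-1-en-2-yl)-1,3-dioxolan-4-yl]-3-methylbut-2-en-1-yl]oxy}-2H-chromen-2-one (both acetal epimers) | C=C(C)[C@@H]1OC(c2ccc(OC)cc2)O[C@H]1C/C(C)=C/COc1ccc2ccc(=O)oc2c1OC | intermediate
18 | 7-{[(2E,5S,6S)-5,6-dihydroxy-3,7-dimethylocta-2,7-dien-1-yl]oxy}-8-methoxy-2H-chromen-2-one | C=C(C)[C@H](O)[C@@H](O)C/C(C)=C/COc1ccc2ccc(=O)oc2c1OC | target

**Totals**
Total step count: 14.
Longest linear sequence: 12 steps (6 → 18, steps 3–14). Steps 1 and 2 are side branches feeding steps 13 and 10.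

**Three steps most likely to fail**

Step 5 (Wittig methylenation of the epimerisable, volatile α-alkoxy ketone 8). The fallback avoids isolating the ketone. It sets out from ester 6: excess MeMgBr (THF, 0 °C) gives the tertiary alcohol (R)-2-(2,2-dimethyl-1,3-dioxolan-4-yl)propan-2-ol F1. Dehydration towards a methyl group with Burgess reagent (toluene, 60 °C) then gives 9, where the route is rejoined.

Step 8 (regiochemistry of the reductive acetal opening). The fallback sets out from diol 10 and differentiates the two hydroxyls stepwise. TBSCl/imidazole silylates the primary OH to give (S)-1-[(tert-butyldimethylsilyl)oxy]-3-methylbut-3-en-2-ol F2. 4-Methoxybenzyl trichloroacetimidate with catalytic CSA gives the PMB ether tert-butyl{[(S)-2-[(4-methoxybenzyl)oxy]-3-methylbut-3-en-1-yl]oxy}dimethylsilane F3. TBAF in THF removes the silyl group to give 12, where the route is rejoined.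

Step 10 (vinylogous aldol: γ/α ratio, E/Z ratio and chelate control on a labile aldehyde). The fallback sets out from 13 and builds the enoate in two C–C steps. A MgBr2·OEt2-mediated chelation-controlled Mukaiyama aldol of 13 with 2-(trimethylsilyloxy)propene gives (4S,5S)-4-hydroxy-5-[(4-methoxybenzyl)oxy]-6-methylhept-6-en-2-one F4. DDQ with 4 Å MS closes it to the acetal ketone 1-[(4S,5S)-2-(4-methoxyphenyl)-5-(prop-1-en-2-yl)-1,3-dioxolan-4-yl]propan-2-one F5. Horner–Wadsworth–Emmons olefination with trimethyl phosphonoacetate (LiCl, DBU, MeCN) and removal of the minor Z-isomer gives 15, where the route is rejoined.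

**Further compounds**
F1 | step 5 | (R)-2-(2,2-dimethyl-1,3-dioxolan-4-yl)propan-2-ol | CC(C)(O)[C@H]1COC(C)(C)O1
F2 | step 8 | (S)-1-[(tert-butyldimethylsilyl)oxy]-3-methylbut-3-en-2-ol | C=C(C)[C@H](O)CO[Si](C)(C)C(C)(C)C
F3 | step 8 | tert-butyl{[(S)-2-[(4-methoxybenzyl)oxy]-3-methylbut-3-en-1-yl]oxy}dimethylsilane | C=C(C)[C@H](OCc1ccc(OC)cc1)CO[Si](C)(C)C(C)(C)C
F4 | step 10 | (4S,5S)-4-hydroxy-5-[(4-methoxybenzyl)oxy]-6-methylhept-6-en-2-one | C=C(C)[C@H](OCc1ccc(OC)cc1)[C@@H](O)CC(C)=O
F5 | step 10 | 1-[(4S,5S)-2-(4-methoxyphenyl)-5-(prop-1-en-2-yl)-1,3-dioxolan-4-yl]propan-2-one (both acetal epimers) | C=C(C)[C@@H]1OC(c2ccc(OC)cc2)O[C@H]1CC(C)=O
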